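**Retrosynthetic overview**

- The strategy rests on ring C of the chromanone (O1, C2, C3, C4, C4a, C8a): C2 and C3 each carry one methyl, trans to each other. Both C–CH3 bonds are therefore made across the C2=C3 bond of a flat, unsubstituted chromone, followed only by removal of two allyl groups.
- The chromone (allyl ether at O5, allyl ester on the C6 side chain) comes from a tricyclic chromone–dihydrocoumarin. Its δ-lactone masks both the future 5-OH and the acid, and forces the pyranone to close on the other phenol oxygen.
- The tricycle comes from a (4R)-5,7-dimethoxy-4-propyldihydrocoumarin by C8 acetylation, chelation-directed O7 demethylation, C6 iodination, enaminone closure of the pyranone and Stille prenylation.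
- The side-chain stereocentre is set by asymmetric conjugate reduction of the Pechmann coumarin from 3,5-dimethoxyphenol and ethyl 3-oxohexanoate.
- Ring order: ring A (benzene) is purchased; the temporary lactone ring forms in step 1; ring C closes in step 6; the lactone is opened in step 8.

Key step: step 9

Assumption: the sense of induction of the two ligand-controlled steps (2 and 9) is not predicted here; each ligand is specified as the enantiomer that gives the stated configuration, to be fixed in a test run.

**Step 1**
Reactants: 1 3,5-dimethoxyphenol; 2 ethyl 3-oxohexanoate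
Product: 3 5,7-dimethoxy-4-propyl-2H-chromen-2-one
Conditions: MeSO3H, neat, 0 °C → rt
Reagents that add atoms: ethyl 3-oxohexanoate (CCCC(=O)CC(=O)OCC)
Why: Pechmann condensation (transesterification, ring closure ortho to the phenol, dehydration); the two ortho positions of the symmetric phenol are equivalent, so a single coumarin should form.

**Step 2**
Reactants: 3 5,7-dimethoxy-4-propyl-2H-chromen-2-one
Product: 5 (4R)-5,7-dimethoxy-4-propylchroman-2-one, via silyl ketene acetal 4 (not isolated)
Conditions: Cu(OAc)2·H2O (3 mol %), DTBM-SEGPHOS (3 mol %, enantiomer giving 4R), (EtO)2MeSiH (1.5 equiv), toluene, 0 °C → rt, no alcohol additive; then aq. NH4F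
Reagents that add atoms: none
Why: Asymmetric conjugate reduction of a β,β-disubstituted unsaturated lactone by phosphine-ligated CuH, in which hydride goes to C4 on the face chosen by the ligand (sets 4R); without a proton source the product rests as silyl ketene acetal 4, which is not reduced further and gives the lactone on work-up.

**Step 3**
Reactants: 5 (4R)-5,7-dimethoxy-4-propylchroman-2-one; 6 acetyl chloride
Product: 7 (4R)-8-acetyl-5,7-dimethoxy-4-propylchroman-2-one
Conditions: AcCl (1.5 equiv), SnCl4 (1.5 equiv), CH2Cl2, −10 °C → rt
Reagents that add atoms: acetyl chloride (CC(=O)Cl)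
Why: Friedel–Crafts acylation, expected at C8 (ortho to 7-OMe, para to 5-OMe) rather than at C6, which lies between two methoxy groups and is further shielded because the C4 substituent pushes the 5-OMe toward it, as in the C8-selective substitution of 5,7-dialkoxychromans; the benzylic centre is not touched.

**Step 4**
Reactants: 7 (4R)-8-acetyl-5,7-dimethoxy-4-propylchroman-2-one
Product: 8 (4R)-8-acetyl-7-hydroxy-5-methoxy-4-propylchroman-2-one
Conditions: BCl3 (1.5 equiv), CH2Cl2, −78 → 0 °C; aq. NaHCO3
Reagents that add atoms: none
Why: Chelation-directed ether cleavage, in which BCl3 bound to the acetyl oxygen cleaves only the ortho 7-OMe; the 5-OMe has no neighbouring carbonyl and the other ortho oxygen is held in the lactone, so it should give the single phenol that is para to the side-chain carbon.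

**Step 5**
Reactants: 8 (4R)-8-acetyl-7-hydroxy-5-methoxy-4-propylchroman-2-one; 9 N-iodosuccinimide
Product: 10 (4R)-8-acetyl-7-hydroxy-6-iodo-5-methoxy-4-propylchroman-2-one
Conditions: NIS (1.05 equiv), TFA (10 mol %), MeCN, 0 °C → rt
Reagents that add atoms: N-iodosuccinimide (O=C1CCC(=O)N1I)
Why: Electrophilic aromatic iodination at C6, the only free ring position, which is ortho to the free phenol and to a methoxy group.

**Step 6**
Reactants: 10 (4R)-8-acetyl-7-hydroxy-6-iodo-5-methoxy-4-propylchroman-2-one; 11 N,N-dimethylformamide dimethyl acetal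
Product: 13 (4R)-6-iodo-5-methoxy-4-propyl-3,4-dihydro-2H,10H-pyrano[2,3-f]chromene-2,10-dione (chromone ring fused at O7/C8 of the dihydrocoumarin), via enaminone 12 (not isolated)
Conditions: Me2NCH(OMe)2 (1.5 equiv), 4 Å MS, toluene, 80 °C; then conc. HCl, CH2Cl2, rt
Reagents that add atoms: N,N-dimethylformamide dimethyl acetal (COC(OC)N(C)C)
Why: Enaminone chromone synthesis (condensation of the methyl ketone with the amide acetal, then acid-induced addition of the 7-OH to the β-carbon and loss of dimethylamine); the lactone holds the other ortho oxygen, so the pyranone can close only on O7, and the sieves take up the methanol that could otherwise open the lactone.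

**Step 7**
Reactants: 13 (4R)-6-iodo-5-methoxy-4-propyl-3,4-dihydro-2H,10H-pyrano[2,3-f]chromene-2,10-dione; 14 tributyl(3-methylbut-2-en-1-yl)stannane
Product: 15 (4R)-5-methoxy-6-(3-methylbut-2-enyl)-4-propyl-3,4-dihydro-2H,10H-pyrano[2,3-f]chromene-2,10-dione
Conditions: Pd(PPh3)4 (5 mol %), DMF, 90 °C
Reagents that add atoms: tributyl(3-methylbut-2-en-1-yl)stannane (CCCC[Sn](CCCC)(CCCC)CC=C(C)C)
Why: Stille cross-coupling of the aryl iodide with the prenylstannane, which normally gives the linear prenyl arene; the prenyl group ends between a methoxy group and the ring oxygen, so no free phenol can later add to it.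

**Step 8**
Reactants: 15 (4R)-5-methoxy-6-(3-methylbut-2-enyl)-4-propyl-3,4-dihydro-2H,10H-pyrano[2,3-f]chromene-2,10-dione; 16 prop-2-en-1-ol; 17 allyl bromide
Product: 19 allyl (R)-3-[5-(allyloxy)-7-methoxy-8-(3-methylbut-2-enyl)-4-oxo-4H-chromen-6-yl]hexanoate, via hydroxychromone allyl ester 18 (not isolated)
Conditions: K2CO3 (3 equiv), allyl alcohol, rt; evaporate; allyl bromide (3 equiv), DMF, 50 °C
Reagents that add atoms: prop-2-en-1-ol (C=CCO); allyl bromide (C=CCBr)
Why: Base-mediated transesterification opens the activated aryl lactone to the allyl ester and the chelated phenoxide (the equilibrium favours alkyl ester plus phenoxide), which is then O-allylated in a Williamson ether synthesis; no hydroxide is used, so the base-sensitive chromone should survive.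

**Step 9**
Reactants: 19 allyl (R)-3-[5-(allyloxy)-7-methoxy-8-(3-methylbut-2-enyl)-4-oxo-4H-chromen-6-yl]hexanoate; 20 methylmagnesium bromide; 21 iodomethane
Product: 23 allyl (R)-3-[(2S,3S)-5-(allyloxy)-7-methoxy-2,3-dimethyl-8-(3-methylbut-2-enyl)-4-oxochroman-6-yl]hexanoate, via bromomagnesium enolate 22 (not isolated)
Conditions: CuBr·SMe2 (5 mol %), 1-[2-(dicyclohexylphosphino)ferrocenyl]ethyldiphenylphosphine (6 mol %, enantiomer giving 2S), MeMgBr (1.3 equiv), CH2Cl2, −78 °C; then MeI (5 equiv), DMPU, −78 → −20 °C; aq. NH4Cl
Reagents that add atoms: methylmagnesium bromide (C[Mg]Br); iodomethane (CI)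
Why: MeMgBr transmetalates to the diphosphine complex of CuBr to give a chiral methyl species of monovalent copper, which binds the C2=C3 bond of the magnesium-activated chromone, adds at C2 through a trivalent copper intermediate and forms the C2–CH3 bond by reductive elimination, leaving enolate 22, which MeI then C-methylates at C3. The closest known reactions are the copper-catalysed enantioselective conjugate addition of Grignard reagents to chromones and the anti-selective alkylation of 2-substituted chroman-4-one enolates, joined here as a tandem conjugate addition–enolate trapping. No ring is closed in this step. C2 (S) is set by the ligand, whose enantiomer is chosen for methyl transfer to the face that gives 2S. C3 (S) is set by the substrate, since MeI enters anti to the new C2 methyl; this is also the more stable trans arrangement, so a cis fraction could be corrected by base equilibration. The step needs 1,4- over 1,2-addition and tolerance of the ester: the vinylogous ester is the only Michael acceptor present, and at −78 °C the catalysed addition should outrun attack of MeMgBr on the saturated allyl ester or on the allyl groups, while the remote side-chain centre is untouched.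

**Step 10**
Reactants: 23 allyl (R)-3-[(2S,3S)-5-(allyloxy)-7-methoxy-2,3-dimethyl-8-(3-methylbut-2-enyl)-4-oxochroman-6-yl]hexanoate
Product: 24 (R)-3-[(2S,3S)-5-hydroxy-7-methoxy-2,3-dimethyl-8-(3-methylbut-2-enyl)-4-oxochroman-6-yl]hexanoic acid (CNP0233409.1)
Conditions: Pd(PPh3)4 (5 mol %), morpholine (6 equiv), THF, rt; cold dilute citric acid work-up
Reagents that add atoms: none
Why: Tsuji–Trost deallylation, in which zerovalent palladium ionises the allyl ester and the allyl aryl ether to π-allyl complexes that morpholine captures; the conditions are mild enough that C2 and C3 should not epimerise, the prenyl group is inert, and the weakly acidic work-up avoids relactonisation onto the 5-OH.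

**Compound list**

1 | 3,5-dimethoxyphenol | COc1cc(O)cc(OC)c1 | starting material
2 | ethyl 3-oxohexanoate | CCCC(=O)CC(=O)OCC | starting material
3 | 5,7-dimethoxy-4-propyl-2H-chromen-2-one | CCCC1=CC(=O)Oc2cc(OC)cc(OC)c12 | intermediate
4 | (4R)-2-{[diethoxy(methyl)silyl]oxy}-5,7-dimethoxy-4-propyl-4H-chromene (silyl ketene acetal) | CCC[C@@H]1C=C(O[Si](C)(OCC)OCC)Oc2cc(OC)cc(OC)c12 | intermediate (not isolated)
5 | (4R)-5,7-dimethoxy-4-propylchroman-2-one | CCC[C@@H]1CC(=O)Oc2cc(OC)cc(OC)c12 | intermediate
6 | acetyl chloride | CC(=O)Cl | starting material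
7 | (4R)-8-acetyl-5,7-dimethoxy-4-propylchroman-2-one | CCC[C@@H]1CC(=O)Oc2c(C(C)=O)c(OC)cc(OC)c12 | intermediate
8 | (4R)-8-acetyl-7-hydroxy-5-methoxy-4-propylchroman-2-one | CCC[C@@H]1CC(=O)Oc2c(C(C)=O)c(O)cc(OC)c12 | intermediate
9 | N-iodosuccinimide | O=C1CCC(=O)N1I | starting material
10 | (4R)-8-acetyl-7-hydroxy-6-iodo-5-methoxy-4-propylchroman-2-one | CCC[C@@H]1CC(=O)Oc2c(C(C)=O)c(O)c(I)c(OC)c12 | intermediate
11 | N,N-dimethylformamide dimethyl acetal | COC(OC)N(C)C | starting material
12 | (4R)-8-[(E)-3-(dimethylamino)prop-2-enoyl]-7-hydroxy-6-iodo-5-methoxy-4-propylchroman-2-one (enaminone) | CCC[C@@H]1CC(=O)Oc2c(C(=O)/C=C/N(C)C)c(O)c(I)c(OC)c12 | intermediate (not isolated)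
13 | (4R)-6-iodo-5-methoxy-4-propyl-3,4-dihydro-2H,10H-pyrano[2,3-f]chromene-2,10-dione | CCC[C@@H]1CC(=O)Oc2c3C(=O)C=COc3c(I)c(OC)c12 | intermediate
14 | tributyl(3-methylbut-2-en-1-yl)stannane | CCCC[Sn](CCCC)(CCCC)CC=C(C)C | starting material
15 | (4R)-5-methoxy-6-(3-methylbut-2-enyl)-4-propyl-3,4-dihydro-2H,10H-pyrano[2,3-f]chromene-2,10-dione | CCC[C@@H]1CC(=O)Oc2c3C(=O)C=COc3c(CC=C(C)C)c(OC)c12 | intermediate
16 | prop-2-en-1-ol (allyl alcohol) | C=CCO | starting material
17 | allyl bromide | C=CCBr | starting material
18 | allyl (R)-3-[5-hydroxy-7-methoxy-8-(3-methylbut-2-enyl)-4-oxo-4H-chromen-6-yl]hexanoate | CCC[C@H](CC(=O)OCC=C)c1c(O)c2c(c(CC=C(C)C)c1OC)OC=CC2=O | intermediate (not isolated)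
19 | allyl (R)-3-[5-(allyloxy)-7-methoxy-8-(3-methylbut-2-enyl)-4-oxo-4H-chromen-6-yl]hexanoate | CCC[C@H](CC(=O)OCC=C)c1c(OCC=C)c2c(c(CC=C(C)C)c1OC)OC=CC2=O | intermediate
20 | methylmagnesium bromide | C[Mg]Br | starting material
21 | iodomethane | CI | starting material
22 | bromomagnesium enolate of allyl (R)-3-[(2S)-5-(allyloxy)-7-methoxy-2-methyl-8-(3-methylbut-2-enyl)-4-oxochroman-6-yl]hexanoate | CCC[C@H](CC(=O)OCC=C)c1c(OCC=C)c2c(c(CC=C(C)C)c1OC)O[C@@H](C)C=C2O[Mg]Br | intermediate (not isolated)
23 | allyl (R)-3-[(2S,3S)-5-(allyloxy)-7-methoxy-2,3-dimethyl-8-(3-methylbut-2-enyl)-4-oxochroman-6-yl]hexanoate | CCC[C@H](CC(=O)OCC=C)c1c(OCC=C)c2c(c(CC=C(C)C)c1OC)O[C@@H](C)[C@H](C)C2=O | intermediate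
24 | (R)-3-[(2S,3S)-5-hydroxy-7-methoxy-2,3-dimethyl-8-(3-methylbut-2-enyl)-4-oxochroman-6-yl]hexanoic acid | CCC[C@H](CC(=O)O)c1c(O)c2c(c(CC=C(C)C)c1OC)O[C@@H](C)[C@H](C)C2=O | target

**Step count and risks**

Total step count: 10. Longest linear sequence: 10 steps (1 → 24).

Steps most likely to fail:

1. Step 9. Methyl is the least reactive Grignard group in these additions, so the catalysed pathway may be slow; uncatalysed addition or attack on the allyl ester would then compete, and facial selectivity would fall. The C-methylation of the magnesium enolate may also be sluggish; on warming, the enolate can open by β-elimination of the aryl oxide, which scrambles C2. Fallback: the two bond formations are decoupled. Setting out from 19, the conjugate addition is run alone and quenched cold with NH4Cl to give allyl (R)-3-[(2S)-5-(allyloxy)-7-methoxy-2-methyl-8-(3-methylbut-2-enyl)-4-oxochroman-6-yl]hexanoate F1. Its lithium enolate (LiHMDS, THF, −78 °C; the ketone α-position is more acidic than the ester α-position) is methylated with MeI at −78 °C, where ring opening is slow. Any cis isomer is equilibrated to trans with DBU. The sequence comes back to the route at 23.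

2. Step 2. The hydride reagent may reduce the lactone further to the lactol, or the peri 5-methoxy group may lower facial selectivity at the crowded β-carbon. Fallback: the same centre is made by C–C instead of C–H bond formation. Setting out from 1, Pd(OAc)2-catalysed hydroarylation and lactonisation with ethyl propiolate in formic acid gives 5,7-dimethoxy-2H-chromen-2-one F2. Copper-catalysed enantioselective conjugate addition of propylmagnesium bromide (CuBr·SMe2, the same ferrocenyl diphosphine class, t-BuOMe, −72 °C), followed by protonation, comes back to the route at 5.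

3. Step 3. Acylation may occur partly at C6, which would be a loss of regiocontrol between the two free ring positions. Fallback: the two positions are made equivalent before acylation. Setting out from 5, methanolysis of the lactone and O-methylation (K2CO3, MeOH; then MeI, DMF) give methyl (R)-3-(2,4,6-trimethoxyphenyl)hexanoate F3. Friedel–Crafts acetylation (AcCl, SnCl4) can then give only methyl (R)-3-(3-acetyl-2,4,6-trimethoxyphenyl)hexanoate F4, because rotation about the aryl–carbon bond interconverts the two free positions. Excess BCl3 (or AlCl3) cleaves the two methoxy groups ortho to the acetyl, giving methyl (R)-3-(3-acetyl-2,4-dihydroxy-6-methoxyphenyl)hexanoate F5. TsOH in hot toluene then closes the lactone on the only phenol ortho to the side chain, and the sequence comes back to the route at 8.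

**Further compounds**

F1 | step 9 | allyl (R)-3-[(2S)-5-(allyloxy)-7-methoxy-2-methyl-8-(3-methylbut-2-enyl)-4-oxochroman-6-yl]hexanoate | CCC[C@H](CC(=O)OCC=C)c1c(OCC=C)c2c(c(CC=C(C)C)c1OC)O[C@@H](C)CC2=O
F2 | step 2 | 5,7-dimethoxy-2H-chromen-2-one | COc1cc(OC)c2C=CC(=O)Oc2c1
F3 | step 3 | methyl (R)-3-(2,4,6-trimethoxyphenyl)hexanoate | CCC[C@H](CC(=O)OC)c1c(OC)cc(OC)cc1OC
F4 | step 3 | methyl (R)-3-(3-acetyl-2,4,6-trimethoxyphenyl)hexanoate | CCC[C@H](CC(=O)OC)c1c(OC)c(C(C)=O)c(OC)cc1OC
F5 | step 3 | methyl (R)-3-(3-acetyl-2,4-dihydroxy-6-methoxyphenyl)hexanoate | CCC[C@H](CC(=O)OC)c1c(O)c(C(C)=O)c(O)cc1OC
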